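The vessel is closed and stirred, gas is held at saturation, and one charge of substrate meets different charges of free catalyst.

common to all: substrate 0.020 M; gas 9.6 mM (held)
- alpha: free catalyst 20 µM; the very flask that is asked about, followed so far
- gamma: free catalyst 10 µM; run made earlier
- flask: free catalyst 20 µM

- alpha (time / s: target / %, substrate / %): 10.0: 0.5, 99.4; 15.0: 0.8, 99.1; 25.0: 2.2, 97.4; 50.0: 5.8, 94.6; 90.0: 12.9, 87.0
- gamma (time / min: target / %, substrate / %): 0.250: 0.3, 99.7; 0.667: 2.0, 98.1; 1.33: 5.0, 94.4; 2.00: 9.7, 90.6; 3.00: 14.3, 85.7

(each reading ± 0.3 percentage points)

- at the start none of the gas is in solution

1. factor on the rate of making target when 50 % of the substrate are converted if free catalyst is charged twice over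
2. factor on the rate when 50 % of the substrate are converted if free catalyst is charged at 200 µM instead

My reckoning starts from two extreme flasks. If free catalyst lasts, flasks at equal conversion differ by their charge, giving a factor of two on doubling. But they reach 50 % at different clock times. At its slope from 50.0 s to 90.0 s, the alpha flask would get there in 4.69 min, and the doubled flask in half of that. The difference of the two times, 2.35 min, is the clock gap: the stretch of any loss running on the clock that the doubled flask is spared.

At the other extreme, free catalyst halves within each gap and the factor is 4. The gamma run speaks against this: per catalyst, its slope from 2.00 min to 3.00 min reads 0.864 of alpha's. Counting that whole fall as loss gives a rough half-life of 6.31 min, longer than the gap. I therefore expect about 2.59 on doubling. At 200 µM, the gap of 4.23 min gives about 15.9, less whatever gas shortfall that load brings.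

The forecast says 1.9 and 7, lower than my figures, holding that “The slopes show the rate is about first order in catalyst at these loadings.”

The flask gives 2.97 and 11.3.

    substrate + partner + free catalyst → target + free catalyst, rate k1*[substrate]*[partner]*[free catalyst]/(1 + ([substrate]/sat1)) (19.8 mM, k = 26500 M⁻² s⁻¹)
    free catalyst → spent catalyst (k = 0.00215 s⁻¹)
    gas ⇌ partner, rate k3*(csat - [partner]) (kL = 0.0347 s⁻¹)

By the step to spent catalyst (catalyst deactivation), free catalyst in the flask has a half-life of 5.4 min, shorter than the 7.21 min needed to reach 50 %, and 39.5 % of it is free at that point. Doubling multiplies that time by 0.473, a clock gap of 3.80 min against the 2.35 min reckoned, and with 200 µM charged, 86.0 % of the catalyst is free catalyst at the same conversion.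

The data are simulated for an exercise, and the scatter is random.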